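**Retrosynthetic overview**

- The last C–C disconnection is the C8–alkene bond: Suzuki coupling of an 8-bromochroman with the (E)-styrylboronate of ring A, whose phenol is carried as a MOM ether and freed in the final step.
- The strategy rests on the pyran ring O1–C2–C3–C4–C4a–C8a. It is the formal [4+2] adduct of an ortho-quinone methide (O1, C8a, C4a, C4) and styrene (C2, C3); C2 (phenyl-bearing, S) is the only stereocentre and is set by a chiral Brønsted acid.
- The methide precursor, a brominated salicyl alcohol, comes from 2-hydroxy-4,6-dimethoxybenzaldehyde by ortho-bromination and reduction. The boronate comes from 3,5-dimethoxy-4-methylphenol by ortho-formylation, MOM protection and boron–Wittig olefination.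
- Ring order: all benzene rings are bought; the pyran ring is the only ring formed, in step 3.

Key step: step 3

Assumption: the sense of induction of the chiral acid cannot be predicted with certainty for a methide that lacks a benzylic substituent; the catalyst enantiomer that leads to the (2S) chroman is to be assigned by a first run.

**Route**

Step 1
Reactants: 1 2-hydroxy-4,6-dimethoxybenzaldehyde
Product: 2 3-bromo-2-hydroxy-4,6-dimethoxybenzaldehyde
Conditions: NBS (1.0 equiv), i-Pr2NH (10 mol %), CH2Cl2, 0 °C
Reagents that add atoms: N-bromosuccinimide, O=C1CCC(=O)N1Br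
Why: Electrophilic aromatic bromination in which the amine-activated N-bromo species is delivered through hydrogen bonding to the phenol, so that substitution should occur at C3 (between OH and OMe) and not at C5, in line with the ortho-to-hydroxyl halogenation known for the corresponding 2-hydroxy-4,6-dimethoxyphenyl ketones; the site is to be confirmed by NOE, since the remaining ring proton of 2 must show contacts to both methoxy groups.

Step 2
Reactants: 2 3-bromo-2-hydroxy-4,6-dimethoxybenzaldehyde
Product: 3 2-bromo-6-(hydroxymethyl)-3,5-dimethoxyphenol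
Conditions: NaBH4, THF/MeOH, 0 °C; neutral work-up (sat. NH4Cl), used at once
Reagents that add atoms: none
Why: Borohydride reduction of an aryl aldehyde that leaves the aryl bromide untouched, with a neutral work-up because traces of acid would already ionise this electron-rich salicyl alcohol.

Step 3
Reactants: 3 2-bromo-6-(hydroxymethyl)-3,5-dimethoxyphenol; 4 styrene
Product: 6 (2S)-8-bromo-5,7-dimethoxy-2-phenylchroman, via ortho-quinone methide 5 (not isolated)
Conditions: 3,3'-bis(2,4,6-triisopropylphenyl)-1,1'-binaphthyl-2,2'-diyl N-triflylphosphoramide (5 mol %, enantiomer giving the (2S) chroman), styrene (5 equiv), PhMe, 0 °C, 3 added slowly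
Reagents that add atoms: none
Why: The strong chiral acid protonates the benzylic hydroxyl of 3 and water leaves, which should give methide 5 held at its oxygen as a hydrogen-bonded ion pair by the phosphoramide anion. The styrene CH2 then bonds to the methide carbon (C3–C4) while positive charge builds at the phenyl-bearing carbon, and the methide oxygen closes O1–C2 in the same asynchronous, inverse-electron-demand [4+2] event, so the pyran ring is closed by cycloaddition and not by a separate cyclisation. The closest known reaction type is the N-triflylphosphoramide-catalysed enantioselective cycloaddition of ortho-quinone methides, generated in situ from ortho-hydroxybenzyl alcohols, with styrenes to give 2-arylchromans; a methide without a benzylic substituent is a less studied case, so the 3,3'-groups of the catalyst may need tuning. C2 is the only new stereocentre and is controlled by the catalyst: the anion bound to the methide oxygen shields one approach, so that one enantiotopic face of styrene is presented to the O1 and C4 termini. Regioselectivity (O1 to the phenyl-bearing carbon) follows from benzylic stabilisation of the developing cation. The needed chemoselectivity over Friedel–Crafts attack by the C6–H of a second arene is secured by the bromine, which blocks the position ortho to the phenol, by the excess of styrene and by the slow addition of 3, while the C5 and C7 methoxy groups (ortho and para to C4a) make ionisation easy at low temperature.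

Step 4
Reactants: 7 3,5-dimethoxy-4-methylphenol
Product: 9 6-hydroxy-2,4-dimethoxy-3-methylbenzaldehyde, via salicyl alcohol 8 (not isolated)
Conditions: MgCl2, Et3N, (CH2O)n, MeCN, reflux; then 1 M HCl
Reagents that add atoms: formaldehyde (as paraformaldehyde), C=O
Why: Magnesium-mediated ortho-formylation of a phenol (Casnati–Skattebøl reaction), in which the magnesium phenoxide adds formaldehyde at the ortho position to give 8 and 8 passes hydride to a second formaldehyde; the two ortho positions of 7 are equivalent and the para position carries the methyl group, so only one isomer can form.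

Step 5
Reactants: 9 6-hydroxy-2,4-dimethoxy-3-methylbenzaldehyde
Product: 10 2,4-dimethoxy-6-(methoxymethoxy)-3-methylbenzaldehyde
Conditions: NaH, DMF, 0 °C; then MOMCl, 0 °C → rt
Reagents that add atoms: chloromethyl methyl ether, COCCl
Why: Williamson-type O-alkylation of the sodium phenoxide, with the hydride base chosen because the phenol is chelated to the aldehyde and reacts sluggishly with amine bases.

Step 6
Reactants: 10 2,4-dimethoxy-6-(methoxymethoxy)-3-methylbenzaldehyde
Product: 12 2-[(E)-2-[2,4-dimethoxy-6-(methoxymethoxy)-3-methylphenyl]ethenyl]-4,4,5,5-tetramethyl-1,3,2-dioxaborolane, via lithium beta-alkoxide 11 (not isolated)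
Conditions: CH2(Bpin)2, LiTMP (from 2,2,6,6-tetramethylpiperidine, n-BuLi), THF, 0 °C; then 10, −78 °C → rt
Reagents that add atoms: bis(4,4,5,5-tetramethyl-1,3,2-dioxaborolan-2-yl)methane, CC1(C)OB(CB2OC(C)(C)C(C)(C)O2)OC1(C)C
Why: Boron–Wittig olefination, in which the lithiated geminal bis(boronate) adds to the aldehyde to give 11 and syn elimination of the B–O unit should give the trans alkenylboronate, because the aryl group and the remaining boryl group sit anti in the four-membered borate.

Step 7
Reactants: 6 (2S)-8-bromo-5,7-dimethoxy-2-phenylchroman; 12 2-[(E)-2-[2,4-dimethoxy-6-(methoxymethoxy)-3-methylphenyl]ethenyl]-4,4,5,5-tetramethyl-1,3,2-dioxaborolane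
Product: 13 (2S)-8-[(E)-2-[2,4-dimethoxy-6-(methoxymethoxy)-3-methylphenyl]ethenyl]-5,7-dimethoxy-2-phenylchroman
Conditions: Pd(OAc)2 (5 mol %), SPhos (10 mol %), K3PO4, PhMe/H2O (10:1), degassed, 90 °C
Reagents that add atoms: none
Why: Suzuki–Miyaura coupling, in which the bulky electron-rich biarylphosphine lets zerovalent palladium insert into the doubly ortho-substituted, electron-rich C8–Br bond and the alkenylboronate transfers with retention of the E geometry, while the MOM ether and the C2 stereocentre are inert to the mildly basic medium.

Step 8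
Reactants: 13 (2S)-8-[(E)-2-[2,4-dimethoxy-6-(methoxymethoxy)-3-methylphenyl]ethenyl]-5,7-dimethoxy-2-phenylchroman
Product: 14 2-[(E)-2-[(2S)-5,7-dimethoxy-2-phenylchroman-8-yl]ethenyl]-3,5-dimethoxy-4-methylphenol (CNP0000264.1)
Conditions: conc. HCl (cat.), MeOH/THF, rt → 40 °C
Reagents that add atoms: none
Why: Acid-catalysed acetal exchange of the MOM ether with methanol under mild conditions that the aryl methyl ethers, the E alkene and the chroman C2–O1 bond (a plain benzyl aryl ether) should survive, so the (2S) centre is kept.

**Compound list**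

1 | 2-hydroxy-4,6-dimethoxybenzaldehyde | O=Cc1c(O)cc(OC)cc1OC | starting material
2 | 3-bromo-2-hydroxy-4,6-dimethoxybenzaldehyde | O=Cc1c(O)c(Br)c(OC)cc1OC | intermediate
3 | 2-bromo-6-(hydroxymethyl)-3,5-dimethoxyphenol | OCc1c(O)c(Br)c(OC)cc1OC | intermediate
4 | styrene | C=Cc1ccccc1 | starting material
5 | 2-bromo-3,5-dimethoxy-6-methylidenecyclohexa-2,4-dien-1-one (ortho-quinone methide) | C=C1C(=O)C(Br)=C(OC)C=C1OC | intermediate
6 | (2S)-8-bromo-5,7-dimethoxy-2-phenylchroman | Brc1c(OC)cc(OC)c2c1O[C@H](c1ccccc1)CC2 | intermediate
7 | 3,5-dimethoxy-4-methylphenol | Cc1c(OC)cc(O)cc1OC | starting material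
8 | 2-(hydroxymethyl)-3,5-dimethoxy-4-methylphenol (formed as its magnesium salt) | OCc1c(O)cc(OC)c(C)c1OC | intermediate
9 | 6-hydroxy-2,4-dimethoxy-3-methylbenzaldehyde | O=Cc1c(O)cc(OC)c(C)c1OC | intermediate
10 | 2,4-dimethoxy-6-(methoxymethoxy)-3-methylbenzaldehyde | O=Cc1c(OCOC)cc(OC)c(C)c1OC | intermediate
11 | lithium 1-[2,4-dimethoxy-6-(methoxymethoxy)-3-methylphenyl]-2,2-bis(4,4,5,5-tetramethyl-1,3,2-dioxaborolan-2-yl)ethan-1-olate (racemic) | [Li+].[O-]C(c1c(OCOC)cc(OC)c(C)c1OC)C(B1OC(C)(C)C(C)(C)O1)B1OC(C)(C)C(C)(C)O1 | intermediate
12 | 2-[(E)-2-[2,4-dimethoxy-6-(methoxymethoxy)-3-methylphenyl]ethenyl]-4,4,5,5-tetramethyl-1,3,2-dioxaborolane | COCOc1cc(OC)c(C)c(OC)c1/C=C/B1OC(C)(C)C(C)(C)O1 | intermediate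
13 | (2S)-8-[(E)-2-[2,4-dimethoxy-6-(methoxymethoxy)-3-methylphenyl]ethenyl]-5,7-dimethoxy-2-phenylchroman | COCOc1cc(OC)c(C)c(OC)c1/C=C/c1c(OC)cc(OC)c2c1O[C@H](c1ccccc1)CC2 | intermediate
14 | 2-[(E)-2-[(2S)-5,7-dimethoxy-2-phenylchroman-8-yl]ethenyl]-3,5-dimethoxy-4-methylphenol | COc1cc(O)c(/C=C/c2c(OC)cc(OC)c3c2O[C@H](c2ccccc2)CC3)c(OC)c1C | target

**Step count**

Total: 8 steps. Longest linear sequence: 5 steps (1 → 2 → 3 → 6 → 13 → 14; the branch from 7 is equally long).

**Steps most likely to fail**

1. Step 3. The methide carbon carries no substituent, so the catalyst must discriminate the styrene faces at a centre remote from its binding site and the enantioselectivity may be poor; self-alkylation of the electron-rich arene and acid-induced oligomerisation of styrene may also consume material. The fallback sets out from 2 and comes back at 6.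
   - Claisen–Schmidt condensation of 2 with acetophenone (KOH, EtOH) should give the chalcone (E)-3-(3-bromo-2-hydroxy-4,6-dimethoxyphenyl)-1-phenylprop-2-en-1-one F1.
   - Chemoselective hydrogenation of the enone C=C (H2, RhCl(PPh3)3, PhMe/EtOH), which spares the aryl bromide and the ketone, should give 3-(3-bromo-2-hydroxy-4,6-dimethoxyphenyl)-1-phenylpropan-1-one F2.
   - Noyori asymmetric transfer hydrogenation (RuCl[(R,R)-TsDPEN](p-cymene), HCO2H/Et3N) should give (1R)-3-(3-bromo-2-hydroxy-4,6-dimethoxyphenyl)-1-phenylpropan-1-ol F3.
   - Intramolecular Mitsunobu etherification (PPh3, DIAD, THF, 0 °C) closes O1–C2 with inversion and should give the (2S) chroman 6.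

2. Step 7. Oxidative addition into the hindered, electron-rich C8–Br bond may be slow, and the hindered alkenylboronate may undergo protodeboronation before it transfers. The fallback sets out from 10 and 6 and comes back at 13.
   - Wittig methylenation of 10 (Ph3PCH3Br, KOt-Bu, THF) should give 2-ethenyl-3,5-dimethoxy-1-(methoxymethoxy)-4-methylbenzene F4.
   - A Mizoroki–Heck reaction of F4 with 6 (Pd[P(t-Bu)3]2 cat., Cy2NMe, dioxane, 100 °C) should form the same C8–alkene bond, the E geometry following from syn beta-hydride elimination, and give 13.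

3. Step 1. Bromination may occur at C5, between the two methoxy groups and para to the hydroxyl, or run on to the dibromide, which would place the coupling handle on the wrong carbon. The fallback moves the bromination to the chroman stage; it sets out from 1 and comes back at 6.
   - NaBH4 reduction of 1 should give 2-(hydroxymethyl)-3,5-dimethoxyphenol F5.
   - Under the conditions of step 3, F5 and styrene 4 should react through 3,5-dimethoxy-6-methylidenecyclohexa-2,4-dien-1-one F6 to give (2S)-5,7-dimethoxy-2-phenylchroman F7.
   - NBS (CH2Cl2, −78 °C) should brominate F7 at C8 to give 6. C8 is the site preferred in 5,7-dialkoxyflavans, because C6 is flanked by two alkoxy groups while C8 lies next to the tied-back ring oxygen.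

**Further compounds**

F1 | step 3 | (E)-3-(3-bromo-2-hydroxy-4,6-dimethoxyphenyl)-1-phenylprop-2-en-1-one | O=C(/C=C/c1c(O)c(Br)c(OC)cc1OC)c1ccccc1
F2 | step 3 | 3-(3-bromo-2-hydroxy-4,6-dimethoxyphenyl)-1-phenylpropan-1-one | O=C(CCc1c(O)c(Br)c(OC)cc1OC)c1ccccc1
F3 | step 3 | (1R)-3-(3-bromo-2-hydroxy-4,6-dimethoxyphenyl)-1-phenylpropan-1-ol | O[C@H](CCc1c(O)c(Br)c(OC)cc1OC)c1ccccc1
F4 | step 7 | 2-ethenyl-3,5-dimethoxy-1-(methoxymethoxy)-4-methylbenzene | C=Cc1c(OCOC)cc(OC)c(C)c1OC
F5 | step 1 | 2-(hydroxymethyl)-3,5-dimethoxyphenol | OCc1c(O)cc(OC)cc1OC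
F6 | step 1 | 3,5-dimethoxy-6-methylidenecyclohexa-2,4-dien-1-one | C=C1C(=O)C=C(OC)C=C1OC
F7 | step 1 | (2S)-5,7-dimethoxy-2-phenylchroman | COc1cc(OC)c2c(c1)O[C@H](c1ccccc1)CC2
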